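common to all: added ligand 5.8 mM
- Saturday's: starting material 0.067 M; second substrate 0.10 M; capture agent 0.10 M; free catalyst 2 mM; run made earlier
- Tuesday's: starting material 0.15 M; second substrate 0.10 M; capture agent 0.10 M; free catalyst 2 mM; run made earlier
- flask: starting material 0.10 M; second substrate 0.100 M; capture agent 0.100 M; free catalyst 2.0 mM

- Saturday's (time / d: target / %, starting material / %): 0.833: 24.8, 73.6; 2.00: 35.2, 60.7; 4.00: 43.2, 54.8; 6.00: 45.3, 52.5
- Tuesday's (time / d: target / %, starting material / %): 0.833: 17.0, 82.0; 2.00: 20.7, 79.7; 4.00: 21.0, 77.4; 6.00: 20.8, 77.2

(scatter of a reading: 0.5 percentage points)

- no earlier run changes the charge of free catalyst; that part of a forecast is a guess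
- no earlier run changes the charge of second substrate; that part of a forecast is a guess

- apparent order in second substrate when 20% of the starting material are converted (percent change of the rate of making target for one percent more second substrate charged)
- apparent order in free catalyst when 20% of the starting material are converted (percent change of the rate of making target for one percent more free catalyst charged)

In a one-step world, I expected starting material and target to reach equilibrium, with the same ratio of the two at the end of both runs. But the last readings gave a ratio of 0.863 in Saturday's run and 0.269 in Tuesday's, so I dropped that picture.

What matched was the amount of target. Dividing c(target) at the last reading by the free catalyst charged gave 15.2 in Saturday's run and 15.6 in Tuesday's. I carried their mean, the turnovers per catalyst (the turnover number), 15.4.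

Perhaps the catalyst simply died with time? Yet at the first reading Tuesday's run held 25.5 mM of target against 16.6 mM in Saturday's, and at the last reading it held 31.2 mM against 30.4 mM. I therefore counted the loss per turnover rather than per day.

A second doubt could not be computed away: both runs had the same catalyst and ligand charges, so my assumption that the stop grows with catalyst remained a guess. So did any order in second substrate, which neither run changed.

I then reckoned the new flask. With all converted starting material counted as target, 20% conversion meant 0.0200 M of target, which spent 65.0% of the count. If the rate follows the catalyst still working, more catalyst at the same conversion both adds to the amount and lowers the share spent, so the order is one over the share unspent, 2.86.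

The forecast gave 2.7 for free catalyst and 1.2 for second substrate, holding that “catalyst is probably lost per turnover”.

The flask gave 3.2 for free catalyst and −0.35 for second substrate.

    starting material + free catalyst ⇌ catalyst intermediate A (K = 3.80 M⁻¹, k = 52.0 M⁻¹ h⁻¹)
    second substrate + free catalyst ⇌ catalyst intermediate B (K = 24.0 M⁻¹, k = 54.0 M⁻¹ h⁻¹)
    free catalyst + added ligand ⇌ idle complex (K = 380 M⁻¹, k = 30.0 M⁻¹ h⁻¹)
    catalyst intermediate A + capture agent → trapped intermediate (k = 61.0 M⁻¹ h⁻¹)
    catalyst intermediate B → free catalyst + second product (k = 0.700 h⁻¹)
    catalyst intermediate A → free catalyst + target (k = 96.0 h⁻¹)

Catalyst intermediate A went on to target and free catalyst at 96 h⁻¹, but into trapped intermediate at 6.10 h⁻¹ with capture agent as charged, a ratio of 15.7. After 10.0 d, this flask held 31.8% target, or 15.9 turnovers per catalyst charged against my 15.4, and trapped intermediate held 99.9% of the catalyst. For twice the free catalyst, the count gave a rate factor of 3.86. The flask with twice the free catalyst gave a factor on the rate of 5.16.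

The readings are simulated on assumed constants; the scatter is artificial.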